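**Strategy.** Ring C is cut at O1–C2 and C4–C4a. This leaves ring A as a phloroglucinol and C2–C3–C4 as a three-carbon dielectrophile. That unit is used as an enantiopure 4-aryl beta-lactone, whose two C–O bonds are spent one after the other in a single flask. A 3,5-protected phloroglucinol phenoxide opens the benzylic C–O bond with inversion (O1–C2, sets 2S). The freed carboxylate, activated as a mixed anhydride, then acylates the adjacent ring-A carbon (C4–C4a). The step exploits the 1,3,5-trioxygenated ring A, in which both CH positions next to O1 are equivalent and highly nucleophilic, and the benzylic, beta-carboxy nature of C2. The lactone comes from 7-prenylbenzofuran-5-carbaldehyde.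

Key step: step 9

Assumption: the target SMILES corresponds to the 2S descriptor (O1 > aryl carbon > C3 > H), the configuration of natural flavanones.

Step 1
Reactants: 1 3-bromo-4-hydroxybenzaldehyde
Product: 2 3-bromo-4-hydroxy-5-iodobenzaldehyde
Conditions: NIS, TsOH (cat.), MeCN, rt
Reagents that add atoms: N-iodosuccinimide O=C1CCC(=O)N1I
Why: Electrophilic aromatic iodination, in which the phenol directs to its only free ortho position because the other ortho position carries Br and the para position carries CHO.

Step 2
Reactants: 2 3-bromo-4-hydroxy-5-iodobenzaldehyde, 3 ethynyltrimethylsilane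
Product: 6 7-bromobenzofuran-5-carbaldehyde, via alkynylphenol 4 (not isolated), via 2-silylbenzofuran 5 (not isolated)
Conditions: PdCl2(PPh3)2, CuI, Et3N, THF, rt then 60 °C; then Bu4NF, wet THF, rt
Reagents that add atoms: none
Why: Sonogashira coupling should occur only at the carbon–iodine bond (oxidative addition to the bromide is far slower at rt), the ortho-alkynylphenol closes by copper-assisted 5-endo-dig heteroannulation on warming, and fluoride removes the C2 silyl group by protodesilylation.

Step 3
Reactants: 6 7-bromobenzofuran-5-carbaldehyde, 7 tributyl(3-methylbut-2-enyl)stannane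
Product: 8 7-(3-methylbut-2-enyl)benzofuran-5-carbaldehyde
Conditions: Pd(PPh3)4, DMF, 90 °C
Reagents that add atoms: none
Why: Stille coupling of the aryl bromide, in which the prenyl group is normally transferred through its unsubstituted carbon under these conditions and the neutral medium spares the aldehyde.

Step 4
Reactants: 8 7-(3-methylbut-2-enyl)benzofuran-5-carbaldehyde, 9 ethyl diazoacetate
Product: 10 ethyl 3-[7-(3-methylbut-2-enyl)benzofuran-5-yl]-3-oxopropanoate
Conditions: NbCl5 (5 mol %), CH2Cl2, rt
Reagents that add atoms: none
Why: Roskamp reaction, in which Lewis-acid-promoted addition of the diazoester to the aldehyde and a 1,2-hydride shift with loss of nitrogen give the beta-keto ester directly.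

Step 5
Reactants: 10 ethyl 3-[7-(3-methylbut-2-enyl)benzofuran-5-yl]-3-oxopropanoate
Product: 11 ethyl (R)-3-hydroxy-3-[7-(3-methylbut-2-enyl)benzofuran-5-yl]propanoate
Conditions: RuCl[(R,R)-TsDPEN](p-cymene) (1 mol %), HCO2H/Et3N 5:2, 30 °C
Reagents that add atoms: none
Why: Noyori–Ikariya asymmetric transfer hydrogenation, in which the (R,R)-catalyst should give the R carbinol of an aryl ketone through its CH/pi-organised six-membered transition state and leaves the prenyl alkene, the benzofuran and the ester untouched.

Step 6
Reactants: 11 ethyl (R)-3-hydroxy-3-[7-(3-methylbut-2-enyl)benzofuran-5-yl]propanoate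
Product: 12 (R)-3-hydroxy-3-[7-(3-methylbut-2-enyl)benzofuran-5-yl]propanoic acid
Conditions: LiOH, THF/H2O, 0 °C; then 1 M HCl to pH 3
Reagents that add atoms: lithium hydroxide [Li+].[OH-]
Why: Ester saponification at low temperature, mild enough to avoid retro-aldol cleavage or dehydration, does not touch the carbinol centre.

Step 7
Reactants: 12 (R)-3-hydroxy-3-[7-(3-methylbut-2-enyl)benzofuran-5-yl]propanoic acid
Product: 14 (R)-4-[7-(3-methylbut-2-enyl)benzofuran-5-yl]oxetan-2-one, via tosyl mixed anhydride 13 (not isolated)
Conditions: TsCl, pyridine, 0 °C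
Reagents that add atoms: none
Why: Beta-lactonisation by carboxyl activation, in which the carboxylate is sulfonylated faster than the alcohol and the hydroxyl then closes the four-membered ring at the acyl carbon, so the C–O bond at the stereocentre is never broken (retention, R).

Step 8
Reactants: 15 phloroglucinol
Product: 16 3,5-bis(methoxymethoxy)phenol
Conditions: MOMCl (2 equiv), iPr2NEt, DMF, 0 °C to rt
Reagents that add atoms: chloromethyl methyl ether COCCl
Why: O-alkylation of two of the three equivalent phenols, limited statistically by the stoichiometry, with the mono-, bis- and tris-ethers separable by chromatography.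

Step 9
Reactants: 14 (R)-4-[7-(3-methylbut-2-enyl)benzofuran-5-yl]oxetan-2-one, 16 3,5-bis(methoxymethoxy)phenol
Product: 20 (S)-5,7-bis(methoxymethoxy)-2-[7-(3-methylbut-2-enyl)benzofuran-5-yl]chroman-4-one, via potassium phenoxide 17 (not isolated), via potassium carboxylate 18 (not isolated), via trifluoroacetyl mixed anhydride 19 (not isolated)
Conditions: 16, KH, 18-crown-6, THF, 0 °C; add 14, −20 °C to rt; then (CF3CO)2O, CH2Cl2, 0 °C
Reagents that add atoms: none
Why: Phenoxide 17 attacks the benzylic carbon of the strained lactone in an SN2 alkyl–oxygen cleavage (O1–C2) and releases carboxylate 18, which trifluoroacetic anhydride converts into mixed anhydride 19, whose acyl carbon is attacked by the ring-A CH ortho to the new ether oxygen in a Friedel–Crafts acylation (C4–C4a). The closest known reaction types are the phenoxide opening of beta-propiolactone and beta-butyrolactone to 3-aryloxy acids and the mixed-anhydride cyclisation of such acids to chroman-4-ones, here run in one flask. Ring C is the only ring closed, by 6-exo-trig attack of the arene on the anhydride carbonyl. C2 is transferred rather than created: backside displacement inverts the R lactone carbon to S, and nothing touches it afterwards because no base is present once the ketone exists. The step needs alkyl over acyl attack and O- over C-alkylation; acyl attack is reversible (the alkoxide re-closes and expels aryloxide) whereas carboxylate formation is not, the benzylic position accelerates SN2, and the crown-separated potassium phenoxide in THF reacts at oxygen. Acylation regiochemistry is degenerate because both CH positions ortho to O1 are equivalent and each is activated by three oxygens, so the intramolecular acylation should outrun trifluoroacetylation and attack on the benzofuran or prenyl group.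

Step 10
Reactants: 20 (S)-5,7-bis(methoxymethoxy)-2-[7-(3-methylbut-2-enyl)benzofuran-5-yl]chroman-4-one
Product: 21 (S)-5,7-dihydroxy-2-[7-(3-methylbut-2-enyl)benzofuran-5-yl]chroman-4-one
Conditions: 3 M aq HCl, MeOH, 45 °C
Reagents that add atoms: none
Why: Acid-catalysed transacetalisation of both aryl MOM ethers to methanol, tolerated because flavanones racemise through base-induced ring opening rather than in dilute acid and the prenyl group has no neighbouring phenol with which to cyclise.

**Compound list**
1 | 3-bromo-4-hydroxybenzaldehyde | O=Cc1ccc(O)c(Br)c1 | starting material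
2 | 3-bromo-4-hydroxy-5-iodobenzaldehyde | O=Cc1cc(Br)c(O)c(I)c1 | intermediate
3 | ethynyltrimethylsilane | C#C[Si](C)(C)C | starting material
4 | 3-bromo-4-hydroxy-5-[(trimethylsilyl)ethynyl]benzaldehyde | O=Cc1cc(Br)c(O)c(C#C[Si](C)(C)C)c1 | intermediate
5 | 7-bromo-2-(trimethylsilyl)benzofuran-5-carbaldehyde | O=Cc1cc(Br)c2oc([Si](C)(C)C)cc2c1 | intermediate
6 | 7-bromobenzofuran-5-carbaldehyde | O=Cc1cc(Br)c2occc2c1 | intermediate
7 | tributyl(3-methylbut-2-enyl)stannane | CCCC[Sn](CCCC)(CCCC)CC=C(C)C | starting material
8 | 7-(3-methylbut-2-enyl)benzofuran-5-carbaldehyde | O=Cc1cc(CC=C(C)C)c2occc2c1 | intermediate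
9 | ethyl diazoacetate | CCOC(=O)C=[N+]=[N-] | starting material
10 | ethyl 3-[7-(3-methylbut-2-enyl)benzofuran-5-yl]-3-oxopropanoate | CCOC(=O)CC(=O)c1cc(CC=C(C)C)c2occc2c1 | intermediate
11 | ethyl (R)-3-hydroxy-3-[7-(3-methylbut-2-enyl)benzofuran-5-yl]propanoate | CCOC(=O)C[C@@H](O)c1cc(CC=C(C)C)c2occc2c1 | intermediate
12 | (R)-3-hydroxy-3-[7-(3-methylbut-2-enyl)benzofuran-5-yl]propanoic acid | OC(=O)C[C@@H](O)c1cc(CC=C(C)C)c2occc2c1 | intermediate
13 | (R)-3-hydroxy-3-[7-(3-methylbut-2-enyl)benzofuran-5-yl]propanoic 4-methylbenzenesulfonic anhydride | Cc1ccc(cc1)S(=O)(=O)OC(=O)C[C@@H](O)c1cc(CC=C(C)C)c2occc2c1 | intermediate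
14 | (R)-4-[7-(3-methylbut-2-enyl)benzofuran-5-yl]oxetan-2-one | O=C1C[C@H](c2cc(CC=C(C)C)c3occc3c2)O1 | intermediate
15 | phloroglucinol | Oc1cc(O)cc(O)c1 | starting material
16 | 3,5-bis(methoxymethoxy)phenol | COCOc1cc(O)cc(OCOC)c1 | intermediate
17 | potassium 3,5-bis(methoxymethoxy)phenoxide | [K+].[O-]c1cc(OCOC)cc(OCOC)c1 | intermediate
18 | potassium (S)-3-[3,5-bis(methoxymethoxy)phenoxy]-3-[7-(3-methylbut-2-enyl)benzofuran-5-yl]propanoate | [K+].[O-]C(=O)C[C@H](Oc1cc(OCOC)cc(OCOC)c1)c1cc(CC=C(C)C)c2occc2c1 | intermediate
19 | (S)-3-[3,5-bis(methoxymethoxy)phenoxy]-3-[7-(3-methylbut-2-enyl)benzofuran-5-yl]propanoic trifluoroacetic anhydride | O=C(OC(=O)C(F)(F)F)C[C@H](Oc1cc(OCOC)cc(OCOC)c1)c1cc(CC=C(C)C)c2occc2c1 | intermediate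
20 | (S)-5,7-bis(methoxymethoxy)-2-[7-(3-methylbut-2-enyl)benzofuran-5-yl]chroman-4-one | CC(C)=CCc1cc([C@@H]2CC(=O)c3c(OCOC)cc(OCOC)cc3O2)cc2ccoc12 | intermediate
21 | (S)-5,7-dihydroxy-2-[7-(3-methylbut-2-enyl)benzofuran-5-yl]chroman-4-one | CC(C)=CCc1cc([C@@H]2CC(=O)c3c(O)cc(O)cc3O2)cc2ccoc12 | target

Total step count: 10. Longest linear sequence: 9 (steps 1 to 7, 9 and 10).

**Steps most likely to fail**

Step 9. The phenoxide may act as a base and open the lactone to the cinnamate. It may also attack the acyl carbon, after which retro-aldol cleavage would erode the configuration, and the benzylic ether may ionise during the acylation. The fallback runs from 11 and 16 back to 20 and makes the C2–O1 bond by alcohol activation instead of lactone opening. Mitsunobu etherification of 11 with 16 (PPh3, DIAD, toluene, 0 °C) should give, with inversion, ethyl (S)-3-[3,5-bis(methoxymethoxy)phenoxy]-3-[7-(3-methylbut-2-enyl)benzofuran-5-yl]propanoate F1. Neutral ester cleavage with Me3SnOH (1,2-dichloroethane, 70 °C) should give (S)-3-[3,5-bis(methoxymethoxy)phenoxy]-3-[7-(3-methylbut-2-enyl)benzofuran-5-yl]propanoic acid F2. F2 is cyclised with (CF3CO)2O in CH2Cl2 at 0 °C to 20.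

Step 7. The activated hydroxy acid may oligomerise or dehydrate, and the aryl lactone may lose carbon dioxide on work-up. The fallback runs from 8 directly to 14 and builds the ring by cycloaddition instead of cyclodehydration. Ketene, generated in the flask from acetyl chloride and iPr2NEt, is combined with aldehyde 8 in a cinchona-alkaloid/LiClO4-catalysed asymmetric [2+2] cycloaddition (CH2Cl2/Et2O, −78 °C). O-trimethylsilylquinidine or its pseudoenantiomer O-trimethylsilylquinine is used, whichever gives the R lactone in a trial run.

Step 3. The prenyl group may be transferred through its substituted terminus (reverse prenylation), and oxidative addition of zerovalent palladium next to the furan oxygen may be sluggish. The fallback runs from 6 back to 8 and installs the chain in two stages. Stille allylation with allyltributylstannane (Pd(PPh3)4, toluene, 100 °C) should give 7-allylbenzofuran-5-carbaldehyde F3. Cross metathesis of F3 with 2-methylbut-2-ene (second-generation Grubbs catalyst, CH2Cl2, 40 °C) should give 8.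

**Further compounds**
F1 | step 9 | ethyl (S)-3-[3,5-bis(methoxymethoxy)phenoxy]-3-[7-(3-methylbut-2-enyl)benzofuran-5-yl]propanoate | CCOC(=O)C[C@H](Oc1cc(OCOC)cc(OCOC)c1)c1cc(CC=C(C)C)c2occc2c1
F2 | step 9 | (S)-3-[3,5-bis(methoxymethoxy)phenoxy]-3-[7-(3-methylbut-2-enyl)benzofuran-5-yl]propanoic acid | OC(=O)C[C@H](Oc1cc(OCOC)cc(OCOC)c1)c1cc(CC=C(C)C)c2occc2c1
F0 | step 7 | none | none
F3 | step 3 | 7-allylbenzofuran-5-carbaldehyde | O=Cc1cc(CC=C)c2occc2c1
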